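## Structural features

The target is a resveratrol dimer built on a 10,11-dihydro-5H-dibenzo[a,d]cycloheptene whose seven-membered ring consists of C7, C8, a1 and a6 of ring A, C8', and d1 and d6 of ring D. A 2,3-dihydrobenzofuran (a5, its oxygen, C7', C8', a6) is fused on the a5–a6 edge, so the a6–C8' bond belongs to both rings. C7 and C7' each carry a 4-hydroxyphenyl group, and free hydroxyls sit on a3, d3 and d5. All three stereocentres are S: C8' and C7' are adjacent and trans on the furan, and the C7 aryl group lies on the face of the seven-membered ring opposite to C7'. Fragile points are the five electron-rich phenols, the doubly benzylic C8'–H, and the benzylic C7'–O bond, which ionises under acid to a para-quinone-methide-type cation. The real difficulty is the hindered a6–C8' bond: both a6 and a2 are ortho to a1 and flanked by an oxygenated carbon, so the bond must be directed to the carbon next to the furan oxygen, and its configuration must be relayed from the remote, handle-free triarylethane centre C7. The key step uses the ortho relationship of a6 to the a5 oxygen: an allyl unit on that oxygen whose far terminus is C8' (already on d1) can pass C8' to a6 by a [3,3] shift, closing the seven-membered ring, freeing the a5 phenol and leaving a vinyl group whose inner carbon becomes C7'.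

## Logic of the disconnections

**26 from 25.** The five O–CH3 bonds are cut last. Methyl ethers are the one phenol protection that passes unchanged through acylation, organomagnesium, 180 °C and periodate chemistry. The forward step must not destroy the C7'–O bond; this is tolerable because the a5 oxygen is held next to C7' and re-closes.

**25 from 24.** The O(a5)–C7' bond is cut, giving a benzylic alcohol beside a phenol. The forward closure runs through a planar cation and is thermodynamically trans-selective, so C7' needs no earlier control. It demands mild acid and no elimination toward C8'.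

**24 from 21 and 22 (through 23).** The C7'–aryl bond is cut; C7' becomes a carbonyl carbon, stored as the hemiacetal in 21 and released in the flask as 23, and the aryl group an organomagnesium reagent. The second 4-oxyphenyl ring disappears from all earlier intermediates. Addition must outrun enolisation at C8'.

**21 from 18 (through 19 and 20).** The C7' carbonyl is traced to the C=C bond of a vinyl group, which is exactly what the sigmatropic step leaves on C8'. The forward cleavage must tolerate a free phenol.

**18 from 16 (key, through 17).** The a6–C8' bond is cut and the a5 oxygen is reconnected to the vinyl terminus with allylic transposition. This removes the seven-membered ring and the C8' stereocentre together and replaces a C–C bond at a hindered arene carbon by an O–CH2 bond. The forward step needs a [3,3] shift across the ring, face selection from C7, and a ring in which only a6 is within reach.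

**16 from 15.** The O–CH2 bond is cut to a phenol and a primary allylic alcohol. An SN2 etherification is the least demanding way to close a strained ring and leaves the alkene geometry untouched. It demands high dilution.

**15 from 12 and 13 (through 14).** The d1–alkene bond and two O–Si bonds are cut. The three-carbon unit arrives with its E geometry fixed, and the aryl bromide comes from the ring-D starting material. The coupling must work at an ortho-branched bromide without touching C7.

**12 from 11.** The C–H bonds at C7 and C8 are removed; C7 is traced to face-selective addition of H2. This demands one alkene geometry and a catalyst that distinguishes the two geminal aryl groups.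

**11 from 5 and 8 (through 9 and 10).** The C7–C8 bond is cut to a benzylic nucleophile and a non-enolisable diaryl ketone, two fragments of similar size. Dehydration must give one geometry.

**8 from 6 and 7.** The C7–d6 bond is cut as an acylation of the bromodimethoxyarene. Regioselectivity next to bromine is required.

**5 from 1 (through 2, 3 and 4).** Only functional-group changes at the benzylic carbon and one O–Si bond are involved. The single free hydroxyl of 1 distinguishes a5 from a3 for the whole route.

## Other disconnections considered

Alternative 1: The cut is the O(a5)–C7' bond, formed last by an enzyme. The substrate would be A1, in which C8' carries a free 4-hydroxybenzyl group and a5 a free hydroxyl. A flavin-dependent 4-alkylphenol oxidase with O2 would remove hydride from the C7' methylene to give quinone methide A2, and the a5 phenol would add to it to give A3.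
- In favour: oxygen is the only oxidant, no carbon is added and later excised, and the one free 4-hydroxyphenyl ring is addressed selectively.
- Against: enzymes of this family are known for small 4-alkylphenols. In A1 the methylene hangs on a triply substituted, doubly benzylic carbon inside a tricycle, so binding is doubtful without protein engineering. Water in the active site competes with the a5 phenol. A1 still needs the seven-membered ring, the a6–C8' bond and both carbon stereocentres, and a [3,3] shift cannot deliver a benzyl group to C8'.
- Comparison: on structure it simplifies only the last ring, whereas the chosen key step builds the carbocycle and C8'. On mechanism the C–O closure is the equal of step 14 (same cationic closure, same trans preference), and the C–H oxidation is the better in redox economy. On step economy it would replace steps 12 to 14 by one operation, but only if A1 were as accessible as 18, which is not evident.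

Alternative 2: The cut is the C7–C8 bond, re-formed as a ring alkene with loss of SO2. The eight-membered sulfone A4 (SO2 between C7 and C8, diaryl ketone at C8') would be halogenated and deprotonated in one pot (KOH on alumina, CBr2F2), and 1,3-elimination with loss of SO2 would give dibenzosuberenone A5.
- In favour: the contraction is well established for cyclic benzylic sulfones, and C–S bonds close an eight-membered ring easily. Ring A can be symmetric, so no a2/a6 question arises. The C8' carbonyl sits next to the a5 methoxy group and would allow chelation-controlled unmasking of that oxygen alone. The C7=C8 alkene is locked in a ring, so its geometry is fixed for an asymmetric hydrogenation; on this point the alternative is the better, since alkene 11 must first be secured as one isomer.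
- Against: A5 is flat and achiral, so all three stereocentres remain to be set (C7 on a hindered cyclic triaryl alkene; C8' and C7' by homologation of a hindered diaryl ketone). Dihalocarbene may add to the electron-rich stilbene. A4 needs a benzophenone and a secondary diarylmethyl sulfide assembled first.
- Comparison: on mechanism the alternative rests on known chemistry and is the safer key step. On structure the chosen step delivers ring, bond, stereocentre and free a5 phenol against ring and alkene. On step economy the alternative should be longer by several steps.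

Alternative 3: Two bonds are cut, a1–C8 and a6–C8', leaving ring A as an aryne and the rest as an indanone. CsF would release aryne A8 from silyl triflate A7. The enolate of β-keto ester A6 would add through C8 to the aryne carbon remote from the methoxy group, the aryl anion would close on the ketone, and fragmentation would insert the arene into the C8–C8' bond to give A9.
- In favour: it is convergent, forming two C–C bonds and the ring in one operation, with regiochemistry set by the aryne methoxy group. Aryne insertion into cyclic β-keto esters is a known ring expansion. C7 of A6 could come from an asymmetric conjugate addition of an arylboronic acid catalysed by [Rh(acac)(C2H4)2] and a chiral bisphosphine, a better-established route to a diarylmethine than the hydrogenation of 11; on the origin of C7 the alternative is the better.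
- Against: the nucleophilic carbon of A6 is flanked by the C7 aryl group, and its ketone is a deactivated, electron-rich aryl ketone, so insertion may lose to simple arylation or aryne side reactions. C8' arrives as a ketone without configuration and must be homologated and set relative to C7. The ester costs a dealkoxycarbonylation step. The a5 oxygen emerges methylated and needs selective cleavage, whereas the chosen step frees it directly.
- Comparison: on structure it forms two bonds against one but no stereocentre. On mechanism it is the better precedented. On step economy it is about equal: short to A9, then three to four extra steps before it meets the sequence of steps 13 to 15.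

Key step: step 11

Remark: 13 and 22 are taken to be purchasable reagents, the (Z) isomer 11 is assumed to be the thermodynamically preferred alkene, and positions are named C7, C8, C7', C8', a1–a6 and d1–d6 as above.

## Route

Step 1
Reactants: 1 methyl 3-hydroxy-5-methoxybenzoate
Product: 2 methyl 3-methoxy-5-{[tri(propan-2-yl)silyl]oxy}benzoate
Conditions: TIPSCl, imidazole, DMF, 25 °C
Reagents that add atoms: chlorotri(propan-2-yl)silane, CC(C)[Si](Cl)(C(C)C)C(C)C
Why: Standard silylation of a phenol; the bulky silyl ether marks the a5 oxygen, tolerates the hydride, Grignard and acid steps that follow and is removed by fluoride in step 9.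

Step 2
Reactants: 2 methyl 3-methoxy-5-{[tri(propan-2-yl)silyl]oxy}benzoate
Product: 3 (3-methoxy-5-{[tri(propan-2-yl)silyl]oxy}phenyl)methanol
Conditions: i-Bu2AlH (2.5 equiv), CH2Cl2, −78 to 0 °C; aq KNaC4H4O6 (potassium sodium tartrate)
Reagents that add atoms: none
Why: Hydride reduction of the ester to the benzylic alcohol; aryl silyl and aryl methyl ethers are inert to i-Bu2AlH at low temperature.

Step 3
Reactants: 3 (3-methoxy-5-{[tri(propan-2-yl)silyl]oxy}phenyl)methanol
Product: 5 [3-(chloromethyl)-5-methoxyphenoxy]tri(propan-2-yl)silane, via benzylic mesylate 4 (not isolated)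
Conditions: MsCl, Et3N, LiCl, THF, 0 to 25 °C
Reagents that add atoms: lithium chloride, [Li+].[Cl-]
Why: Sulfonylation then SN2 displacement of the benzylic mesylate by chloride in one flask; the near-neutral medium spares the silyl ether, and the meta-oxygenated benzyl chloride does not ionise readily.

Step 4
Reactants: 6 1-bromo-3,5-dimethoxybenzene; 7 4-methoxybenzoyl chloride
Product: 8 (2-bromo-4,6-dimethoxyphenyl)(4-methoxyphenyl)methanone
Conditions: AlCl3 (1.2 equiv), CH2Cl2, 0 °C
Reagents that add atoms: none
Why: Friedel–Crafts acylation forming the C7–d6 bond; attack next to bromine (para to one methoxy group) is preferred over the position flanked by two methoxy groups, and low temperature limits demethylation of the ortho methoxy group by AlCl3.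

Step 5
Reactants: 5 [3-(chloromethyl)-5-methoxyphenoxy]tri(propan-2-yl)silane; 8 (2-bromo-4,6-dimethoxyphenyl)(4-methoxyphenyl)methanone
Product: 10 1-(2-bromo-4,6-dimethoxyphenyl)-1-(4-methoxyphenyl)-2-(3-methoxy-5-{[tri(propan-2-yl)silyl]oxy}phenyl)ethan-1-ol (racemic), via benzylic Grignard reagent 9 (not isolated)
Conditions: Mg, I2 (cat.), Et2O, 0 to 25 °C (slow addition of 5); then 8, THF, 0 to 25 °C; aq NH4Cl
Reagents that add atoms: none
Why: Grignard addition to a non-enolisable diaryl ketone forms the C7–C8 bond; slow generation of 9 from the chloride limits Wurtz coupling, and a benzylic organomagnesium does not exchange with the aryl bromide.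

Step 6
Reactants: 10 1-(2-bromo-4,6-dimethoxyphenyl)-1-(4-methoxyphenyl)-2-(3-methoxy-5-{[tri(propan-2-yl)silyl]oxy}phenyl)ethan-1-ol
Product: 11 (Z)-{3-[2-(2-bromo-4,6-dimethoxyphenyl)-2-(4-methoxyphenyl)ethenyl]-5-methoxyphenoxy}tri(propan-2-yl)silane
Conditions: TsOH·H2O (5 mol%), toluene, reflux with azeotropic removal of water; crystallisation
Reagents that add atoms: none
Why: Acid-catalysed E1 dehydration; only C8 carries β-hydrogens, and reversible protonation should equilibrate the alkene to the (Z) isomer, which keeps ring A and the 4-methoxyphenyl ring in a planar trans-stilbene unit while the di-ortho-substituted ring D twists out of plane; residual (E) isomer is removed and can be re-equilibrated.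

Step 7
Reactants: 11 (Z)-{3-[2-(2-bromo-4,6-dimethoxyphenyl)-2-(4-methoxyphenyl)ethenyl]-5-methoxyphenoxy}tri(propan-2-yl)silane
Product: 12 (S)-{3-[2-(2-bromo-4,6-dimethoxyphenyl)-2-(4-methoxyphenyl)ethyl]-5-methoxyphenoxy}tri(propan-2-yl)silane
Conditions: [Ir(cod)(t-Bu-PHOX)]B[C6H3-3,5-(CF3)2]4 (2 mol%, ligand enantiomer chosen for the S product), H2 (50 bar), CH2Cl2, 25 °C
Reagents that add atoms: none
Why: Asymmetric hydrogenation of an unfunctionalised trisubstituted aryl alkene by the cationic [Ir(cod)(t-Bu-PHOX)]+ complex; the single alkene geometry and the steric contrast between the twisted ring D and the flat stilbene unit let the catalyst pocket select one face, setting C7 as S, while the aryl bromide and silyl ether are inert.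

Step 8
Reactants: 12 (S)-{3-[2-(2-bromo-4,6-dimethoxyphenyl)-2-(4-methoxyphenyl)ethyl]-5-methoxyphenoxy}tri(propan-2-yl)silane; 13 (E)-tert-butyldimethyl{[3-(4,4,5,5-tetramethyl-1,3,2-dioxaborolan-2-yl)prop-2-en-1-yl]oxy}silane
Product: 14 tert-butyl{[(2E)-3-{2-[(1S)-1-(4-methoxyphenyl)-2-(3-methoxy-5-{[tri(propan-2-yl)silyl]oxy}phenyl)ethyl]-3,5-dimethoxyphenyl}prop-2-en-1-yl]oxy}dimethylsilane
Conditions: Pd(OAc)2 (5 mol%), SPhos (10 mol%), K3PO4, toluene/H2O, 90 °C
Reagents that add atoms: none
Why: Suzuki–Miyaura coupling with retention of the (E) geometry of the alkenylboronate; the biaryl phosphine copes with the ortho-branched, electron-rich aryl bromide, and C7 is not acidic enough to epimerise under phosphate base.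

Step 9
Reactants: 14 tert-butyl{[(2E)-3-{2-[(1S)-1-(4-methoxyphenyl)-2-(3-methoxy-5-{[tri(propan-2-yl)silyl]oxy}phenyl)ethyl]-3,5-dimethoxyphenyl}prop-2-en-1-yl]oxy}dimethylsilane
Product: 15 3-[(2S)-2-{2-[(1E)-3-hydroxyprop-1-en-1-yl]-4,6-dimethoxyphenyl}-2-(4-methoxyphenyl)ethyl]-5-methoxyphenol
Conditions: TBAF (2.5 equiv), THF, 0 to 25 °C
Reagents that add atoms: none
Why: Fluoride cleaves both silyl ethers in one operation and releases exactly the two hydroxyls that are to be joined, the a5 phenol and the allylic alcohol.

Step 10
Reactants: 15 3-[(2S)-2-{2-[(1E)-3-hydroxyprop-1-en-1-yl]-4,6-dimethoxyphenyl}-2-(4-methoxyphenyl)ethyl]-5-methoxyphenol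
Product: 16 (S,E)-macrocyclic cinnamyl aryl ether (eleven-membered ring C7–C8–a1–a6–a5–O–CH2–CH=CH–d1–d6; 4-methoxyphenyl on C7; methoxy on a3, d3, d5)
Conditions: PPh3, DIAD, toluene, slow addition to 0.002 M, 25 °C
Reagents that add atoms: none
Why: Intramolecular Mitsunobu etherification of a phenol by a primary allylic alcohol (SN2 at the CH2 carbon, alkene geometry untouched); slow addition at high dilution favours ring closure over oligomerisation, and the phenol is the only acidic pronucleophile.

Step 11
Reactants: 16 (S,E)-macrocyclic cinnamyl aryl ether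
Product: 18 (5S,10S)-5-ethenyl-2,7,9-trimethoxy-10-(4-methoxyphenyl)-10,11-dihydro-5H-dibenzo[a,d][7]annulen-4-ol, via ortho-dienone 17 (not isolated)
Conditions: N,N-diethylaniline (0.01 M, degassed), 180 °C, sealed tube
Reagents that add atoms: none
Why: Proposed new method: a concerted suprafacial [3,3] shift across the eleven-membered ring should join the alkene carbon C8' to the inward-pointing carbon a6 while the O–CH2 bond breaks, giving dienone 17, which enolises to phenol 18; the closest known reactions are the thermal aromatic Claisen rearrangement of open-chain aryl cinnamyl ethers and the ring-contracting Ireland–Claisen rearrangement of macrolactones. The seven-membered ring is thus closed not by attack on an electrophile but by transannular ring contraction (eleven to seven), the six-atom pericyclic array being fused to the new ring along the forming a6–C8' bond. In the meta-bridged macrocycle the middle of the bridge (C8', d1) lies over the face of ring A at a6, so the termini are held close and ring strain is released, which should lower the barrier relative to open-chain cinnamyl ethers. With the (E) alkene a chair-like array places ring D on the a1 side, where the C7–C8 tether needs it, whereas a (Z) alkene would force ring D over ring A. The new centre C8' is controlled by C7: allylic 1,3-strain with the d5 methoxy group keeps H7 in the plane of ring D and the 4-methoxyphenyl group pseudo-axial on the nascent ring, and only one alkene face fits a chair-like seven-membered ring with that arrangement; it delivers the vinyl group pseudo-equatorial and trans to the C7 aryl group, that is S at C8'. Regioselectivity is enforced by the ring, because bonding at a4 would require a para-bridged product. The amine solvent buffers traces of acid, suppressing ionisation of the allyl ether and addition of the new phenol to the vinyl group.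

Step 12
Reactants: 18 (5S,10S)-5-ethenyl-2,7,9-trimethoxy-10-(4-methoxyphenyl)-10,11-dihydro-5H-dibenzo[a,d][7]annulen-4-ol
Product: 21 (7S,8'S)-lactol (2-hydroxy-2,3-dihydrobenzofuran on the a5–a6 edge; C7' bears OH as a mixture of anomers; four methyl ethers), via vicinal diol 19 (not isolated), via hydroxy aldehyde 20 (not isolated)
Conditions: K2OsO4·2H2O (2 mol%), NaIO4 (4 equiv), 2,6-lutidine, dioxane/H2O, 0 to 25 °C
Reagents that add atoms: sodium periodate, [Na+].[O-]I(=O)(=O)=O
Why: Lemieux–Johnson oxidation: dihydroxylation of the only alkene (the new oxygen comes from periodate by way of K2OsO4), periodate cleavage of 19 and capture of aldehyde 20 by the neighbouring a5 phenol as the lactol, which masks the epimerisable α,α-diaryl aldehyde; 2,6-lutidine keeps the medium near neutral so that the lactol does not dehydrate to a benzofuran.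

Step 13
Reactants: 21 (7S,8'S)-lactol; 22 (4-methoxyphenyl)magnesium bromide
Product: 24 (5S,10S)-5-[hydroxy(4-methoxyphenyl)methyl]-2,7,9-trimethoxy-10-(4-methoxyphenyl)-10,11-dihydro-5H-dibenzo[a,d][7]annulen-4-ol (carbinol epimers), via ring-opened bromomagnesium phenoxide aldehyde 23 (not isolated)
Conditions: 22 (4 equiv), LaCl3·2LiCl (0.3 equiv), THF, −20 to 25 °C; aq NH4Cl
Reagents that add atoms: none
Why: One equivalent of 22 deprotonates the lactol, whose bromomagnesium lactolate opens to the phenoxide aldehyde 23, and a second equivalent adds to that aldehyde (Grignard addition), LaCl3·2LiCl favouring carbonyl addition over enolisation at C8'. The configuration formed at C7' is irrelevant because step 14 erases it.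

Step 14
Reactants: 24 (5S,10S)-5-[hydroxy(4-methoxyphenyl)methyl]-2,7,9-trimethoxy-10-(4-methoxyphenyl)-10,11-dihydro-5H-dibenzo[a,d][7]annulen-4-ol
Product: 25 (7S,7'S,8'S)-ampelopsin B penta-O-methyl ether
Conditions: TsOH·H2O (10 mol%), CH2Cl2, 0 to 25 °C
Reagents that add atoms: none
Why: Acid ionises the benzylic alcohol to a 4-methoxybenzyl cation that the a5 phenol traps in a five-membered ring closure; the closure is reversible, so both carbinol epimers should converge on the trans-2,3-disubstituted dihydrobenzofuran (C7' S).

Step 15
Reactants: 25 (7S,7'S,8'S)-ampelopsin B penta-O-methyl ether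
Product: 26 ampelopsin B, (7S,7'S,8'S)
Conditions: BBr3 (12 equiv), CH2Cl2, −78 to 25 °C; MeOH, then H2O
Reagents that add atoms: none
Why: Exhaustive cleavage of the five aryl methyl ethers by BBr3 (bromide attacks the methyl group of the boron-complexed ether); if the benzylic C7'–O bond ionises, the a5 oxygen is held beside C7' and re-closes to the same trans-fused ring on work-up.

## Compound list

1 | methyl 3-hydroxy-5-methoxybenzoate | COC(=O)c1cc(O)cc(OC)c1 | starting material
2 | methyl 3-methoxy-5-{[tri(propan-2-yl)silyl]oxy}benzoate | COC(=O)c1cc(OC)cc(O[Si](C(C)C)(C(C)C)C(C)C)c1 | intermediate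
3 | (3-methoxy-5-{[tri(propan-2-yl)silyl]oxy}phenyl)methanol | COc1cc(CO)cc(O[Si](C(C)C)(C(C)C)C(C)C)c1 | intermediate
4 | 3-methoxy-5-{[tri(propan-2-yl)silyl]oxy}benzyl methanesulfonate | COc1cc(COS(C)(=O)=O)cc(O[Si](C(C)C)(C(C)C)C(C)C)c1 | intermediate
5 | [3-(chloromethyl)-5-methoxyphenoxy]tri(propan-2-yl)silane | COc1cc(CCl)cc(O[Si](C(C)C)(C(C)C)C(C)C)c1 | intermediate
6 | 1-bromo-3,5-dimethoxybenzene | COc1cc(Br)cc(OC)c1 | starting material
7 | 4-methoxybenzoyl chloride | COc1ccc(C(Cl)=O)cc1 | starting material
8 | (2-bromo-4,6-dimethoxyphenyl)(4-methoxyphenyl)methanone | COc1ccc(C(=O)c2c(Br)cc(OC)cc2OC)cc1 | intermediate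
9 | (3-methoxy-5-{[tri(propan-2-yl)silyl]oxy}benzyl)magnesium chloride | COc1cc(C[Mg]Cl)cc(O[Si](C(C)C)(C(C)C)C(C)C)c1 | intermediate
10 | 1-(2-bromo-4,6-dimethoxyphenyl)-1-(4-methoxyphenyl)-2-(3-methoxy-5-{[tri(propan-2-yl)silyl]oxy}phenyl)ethan-1-ol (racemic) | COc1ccc(C(O)(Cc2cc(OC)cc(O[Si](C(C)C)(C(C)C)C(C)C)c2)c2c(Br)cc(OC)cc2OC)cc1 | intermediate
11 | (Z)-{3-[2-(2-bromo-4,6-dimethoxyphenyl)-2-(4-methoxyphenyl)ethenyl]-5-methoxyphenoxy}tri(propan-2-yl)silane (ring A cis to ring D) | COc1ccc(/C(=C/c2cc(OC)cc(O[Si](C(C)C)(C(C)C)C(C)C)c2)c2c(Br)cc(OC)cc2OC)cc1 | intermediate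
12 | (S)-{3-[2-(2-bromo-4,6-dimethoxyphenyl)-2-(4-methoxyphenyl)ethyl]-5-methoxyphenoxy}tri(propan-2-yl)silane | COc1ccc([C@H](Cc2cc(OC)cc(O[Si](C(C)C)(C(C)C)C(C)C)c2)c2c(Br)cc(OC)cc2OC)cc1 | intermediate
13 | (E)-tert-butyldimethyl{[3-(4,4,5,5-tetramethyl-1,3,2-dioxaborolan-2-yl)prop-2-en-1-yl]oxy}silane | CC(C)(C)[Si](C)(C)OC/C=C/B1OC(C)(C)C(C)(C)O1 | starting material
14 | tert-butyl{[(2E)-3-{2-[(1S)-1-(4-methoxyphenyl)-2-(3-methoxy-5-{[tri(propan-2-yl)silyl]oxy}phenyl)ethyl]-3,5-dimethoxyphenyl}prop-2-en-1-yl]oxy}dimethylsilane | COc1ccc([C@H](Cc2cc(OC)cc(O[Si](C(C)C)(C(C)C)C(C)C)c2)c2c(/C=C/CO[Si](C)(C)C(C)(C)C)cc(OC)cc2OC)cc1 | intermediate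
15 | 3-[(2S)-2-{2-[(1E)-3-hydroxyprop-1-en-1-yl]-4,6-dimethoxyphenyl}-2-(4-methoxyphenyl)ethyl]-5-methoxyphenol | COc1ccc([C@H](Cc2cc(OC)cc(O)c2)c2c(/C=C/CO)cc(OC)cc2OC)cc1 | intermediate
16 | (S,E)-macrocyclic cinnamyl aryl ether (eleven-membered ring C7–C8–a1–a6–a5–O–CH2–CH=CH–d1–d6; 4-methoxyphenyl on C7; methoxy on a3, d3, d5) | COc1ccc([C@@H]2Cc3cc(OC)cc(c3)OC/C=C/c3cc(OC)cc(OC)c32)cc1 | intermediate
17 | ortho-dienone tautomer of 18 (a5 carbonyl; a6 sp3 bearing H and C8') | COc1ccc([C@@H]2CC3=CC(OC)=CC(=O)[C@@H]3[C@@H](C=C)c3cc(OC)cc(OC)c32)cc1 | intermediate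
18 | (5S,10S)-5-ethenyl-2,7,9-trimethoxy-10-(4-methoxyphenyl)-10,11-dihydro-5H-dibenzo[a,d][7]annulen-4-ol | COc1ccc([C@@H]2Cc3cc(OC)cc(O)c3[C@@H](C=C)c3cc(OC)cc(OC)c32)cc1 | intermediate
19 | 1-[(5S,10S)-4-hydroxy-2,7,9-trimethoxy-10-(4-methoxyphenyl)-10,11-dihydro-5H-dibenzo[a,d][7]annulen-5-yl]ethane-1,2-diol (carbinol epimers) | COc1ccc([C@@H]2Cc3cc(OC)cc(O)c3[C@H](c3cc(OC)cc(OC)c32)C(O)CO)cc1 | intermediate
20 | (5S,10S)-4-hydroxy-2,7,9-trimethoxy-10-(4-methoxyphenyl)-10,11-dihydro-5H-dibenzo[a,d][7]annulene-5-carbaldehyde | COc1ccc([C@@H]2Cc3cc(OC)cc(O)c3[C@H](c3cc(OC)cc(OC)c32)C=O)cc1 | intermediate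
21 | (7S,8'S)-lactol (2-hydroxy-2,3-dihydrobenzofuran on the a5–a6 edge; C7' anomers; four methyl ethers) | COc1ccc([C@@H]2Cc3cc(OC)cc4c3[C@H](c3cc(OC)cc(OC)c32)C(O)O4)cc1 | intermediate
22 | (4-methoxyphenyl)magnesium bromide | COc1ccc([Mg]Br)cc1 | starting material
23 | bromomagnesium (5S,10S)-5-formyl-2,7,9-trimethoxy-10-(4-methoxyphenyl)-10,11-dihydro-5H-dibenzo[a,d][7]annulen-4-olate (ring-opened magnesium salt of lactol 21) | COc1ccc([C@@H]2Cc3cc(OC)cc(O[Mg]Br)c3[C@H](c3cc(OC)cc(OC)c32)C=O)cc1 | intermediate
24 | (5S,10S)-5-[hydroxy(4-methoxyphenyl)methyl]-2,7,9-trimethoxy-10-(4-methoxyphenyl)-10,11-dihydro-5H-dibenzo[a,d][7]annulen-4-ol (carbinol epimers) | COc1ccc([C@@H]2Cc3cc(OC)cc(O)c3[C@H](c3cc(OC)cc(OC)c32)C(O)c2ccc(OC)cc2)cc1 | intermediate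
25 | (7S,7'S,8'S)-ampelopsin B penta-O-methyl ether | COc1ccc([C@@H]2Cc3cc(OC)cc4c3[C@H](c3cc(OC)cc(OC)c32)[C@@H](c2ccc(OC)cc2)O4)cc1 | intermediate
26 | ampelopsin B, (7S,7'S,8'S) | Oc1ccc([C@@H]2Cc3cc(O)cc4c3[C@H](c3cc(O)cc(O)c32)[C@@H](c2ccc(O)cc2)O4)cc1 | target

## Step count and least certain steps

Total: 15 steps. Longest linear sequence: 14 steps (from 1 through steps 1–3 and 5–15); step 4 is the only side branch.

**Step 11 (key step).** The most likely failure is that the strained macrocycle reacts by a non-concerted path (homolysis or ionisation of the O–allyl bond followed by oligomerisation or a [1,3] shift) before the ordered array is reached. The second is loss of facial selectivity if a boat-like array competes. Fallback by known chemistry, from 12 back to 18: bromine–lithium exchange on 12 (n-BuLi, THF, −78 °C) and formylation with DMF should give the ring-D aryl aldehyde F1, and TBAF then frees the phenol aldehyde F2. Conversion of F2 into its bromomagnesium phenoxide (EtMgBr, one equivalent, toluene) should trigger chelation-directed ortho-hydroxyalkylation; only a6 is in reach, so this closes the seven-membered ring as the cyclic ortho-hydroxybenzylic alcohol F3. Excess vinylmagnesium bromide in warm THF should convert F3 into the ortho-quinone methide and add to C8' in a 1,4 sense from the face away from the C7 aryl group, rejoining the route at 18.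

**Step 7.** Hydrogenation may stall because the di-ortho-substituted ring shields the alkene, and enantiomeric purity may erode if the alkene isomerises before reduction. Fallback, from 11 back to 12: hydrogenation with the achiral catalyst [Ir(cod)(PCy3)(py)]PF6 to the racemic triarylethane F4, followed by preparative chromatography on a chiral stationary phase, which returns the S enantiomer 12.

**Step 10.** Intermolecular etherification may outrun closure of the strained ring, and attack at the benzylic alkene carbon (SN2') may compete. Fallback that closes a different bond, from 12 back to 16: TBAF on 12 gives the bromo phenol F5, and alkylation of F5 with (E)-2-(3-chloroprop-1-en-1-yl)-4,4,5,5-tetramethyl-1,3,2-dioxaborolane (K2CO3, NaI, acetone) gives the allyl aryl ether boronate F6. Intramolecular Suzuki–Miyaura coupling of F6 at high dilution (Pd(OAc)2, SPhos, K3PO4) closes the d1–alkene bond with retention of geometry, returning to 16; the catalyst loading is kept low to limit ionisation of the allyl ether by zerovalent palladium.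

**Step 12.** Periodate may over-oxidise the free electron-rich phenol, and the lactol may dehydrate or epimerise at C8' through its open form. Fallback, from 18 back to 24: acetylation of 18 (Ac2O, pyridine) gives the aryl acetate F7, and the same K2OsO4/NaIO4 cleavage gives the acetoxy aldehyde F8. Excess 22 adds to the aldehyde and removes the acetate in the same flask, returning to 24.

**Step 15.** The Lewis acid may ionise the benzylic C7'–O bond faster than it demethylates, leading to bromide capture, elimination toward C8' or epimerisation. Fallback that reverses the order of events, from 24 back to 26: exhaustive demethylation of 24 with BBr3 before the furan exists, then aqueous acidic work-up. The hexaphenolic benzylic alcohol F9 (or its bromide) ionises at C7' and is closed by the a5 phenol to the thermodynamically favoured trans ring, giving 26.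

## Further compounds

F1 | step 11 | 2-[(1S)-1-(4-methoxyphenyl)-2-(3-methoxy-5-{[tri(propan-2-yl)silyl]oxy}phenyl)ethyl]-3,5-dimethoxybenzaldehyde | COc1ccc([C@H](Cc2cc(OC)cc(O[Si](C(C)C)(C(C)C)C(C)C)c2)c2c(C=O)cc(OC)cc2OC)cc1
F2 | step 11 | 2-[(1S)-2-(3-hydroxy-5-methoxyphenyl)-1-(4-methoxyphenyl)ethyl]-3,5-dimethoxybenzaldehyde | COc1ccc([C@H](Cc2cc(OC)cc(O)c2)c2c(C=O)cc(OC)cc2OC)cc1
F3 | step 11 | (10S)-2,7,9-trimethoxy-10-(4-methoxyphenyl)-10,11-dihydro-5H-dibenzo[a,d][7]annulene-4,5-diol (C5 epimers) | COc1ccc([C@@H]2Cc3cc(OC)cc(O)c3C(O)c3cc(OC)cc(OC)c32)cc1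
F4 | step 7 | racemic {3-[2-(2-bromo-4,6-dimethoxyphenyl)-2-(4-methoxyphenyl)ethyl]-5-methoxyphenoxy}tri(propan-2-yl)silane | COc1ccc(C(Cc2cc(OC)cc(O[Si](C(C)C)(C(C)C)C(C)C)c2)c2c(Br)cc(OC)cc2OC)cc1
F5 | step 10 | 3-[(2S)-2-(2-bromo-4,6-dimethoxyphenyl)-2-(4-methoxyphenyl)ethyl]-5-methoxyphenol | COc1ccc([C@H](Cc2cc(OC)cc(O)c2)c2c(Br)cc(OC)cc2OC)cc1
F6 | step 10 | 2-[(1E)-3-{3-[(2S)-2-(2-bromo-4,6-dimethoxyphenyl)-2-(4-methoxyphenyl)ethyl]-5-methoxyphenoxy}prop-1-en-1-yl]-4,4,5,5-tetramethyl-1,3,2-dioxaborolane | COc1ccc([C@H](Cc2cc(OC)cc(OC/C=C/B3OC(C)(C)C(C)(C)O3)c2)c2c(Br)cc(OC)cc2OC)cc1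
F7 | step 12 | (5S,10S)-5-ethenyl-2,7,9-trimethoxy-10-(4-methoxyphenyl)-10,11-dihydro-5H-dibenzo[a,d][7]annulen-4-yl acetate | COc1ccc([C@@H]2Cc3cc(OC)cc(OC(C)=O)c3[C@@H](C=C)c3cc(OC)cc(OC)c32)cc1
F8 | step 12 | (5S,10S)-5-formyl-2,7,9-trimethoxy-10-(4-methoxyphenyl)-10,11-dihydro-5H-dibenzo[a,d][7]annulen-4-yl acetate | COc1ccc([C@@H]2Cc3cc(OC)cc(OC(C)=O)c3[C@H](c3cc(OC)cc(OC)c32)C=O)cc1
F9 | step 15 | (5S,10S)-5-[hydroxy(4-hydroxyphenyl)methyl]-10-(4-hydroxyphenyl)-10,11-dihydro-5H-dibenzo[a,d][7]annulene-2,4,7,9-tetrol (carbinol epimers) | Oc1ccc([C@@H]2Cc3cc(O)cc(O)c3[C@H](c3cc(O)cc(O)c32)C(O)c2ccc(O)cc2)cc1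
A1 | alternative 1 | (5S,10S)-5-(4-hydroxybenzyl)-2,7,9-trimethoxy-10-(4-methoxyphenyl)-10,11-dihydro-5H-dibenzo[a,d][7]annulen-4-ol | COc1ccc([C@@H]2Cc3cc(OC)cc(O)c3[C@@H](Cc3ccc(O)cc3)c3cc(OC)cc(OC)c32)cc1
A2 | alternative 1 | para-quinone methide of A1 (C7' exocyclic to a cyclohexadienone) | COc1ccc([C@@H]2Cc3cc(OC)cc(O)c3[C@@H](C=C3C=CC(=O)C=C3)c3cc(OC)cc(OC)c32)cc1
A3 | alternative 1 | (7S,7'S,8'S)-ampelopsin B tetramethyl ether with free 4-hydroxyphenyl group on C7' | COc1ccc([C@@H]2Cc3cc(OC)cc4c3[C@H](c3cc(OC)cc(OC)c32)[C@@H](c2ccc(O)cc2)O4)cc1
A4 | alternative 2 | eight-membered dibenzylic sulfone ketone (SO2 between C7 and C8; ketone at C8'; methoxy on a3, a5, d3, d5; 4-methoxyphenyl on C7) | COc1ccc(C2c3c(OC)cc(OC)cc3C(=O)c3c(OC)cc(OC)cc3CS2(=O)=O)cc1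
A5 | alternative 2 | 2,4,7,9-tetramethoxy-10-(4-methoxyphenyl)-5H-dibenzo[a,d][7]annulen-5-one | COc1ccc(C2=Cc3cc(OC)cc(OC)c3C(=O)c3cc(OC)cc(OC)c32)cc1
A6 | alternative 3 | methyl (3S)-4,6-dimethoxy-3-(4-methoxyphenyl)-1-oxo-2,3-dihydro-1H-indene-2-carboxylate (C2 epimers) | COC(=O)C1C(=O)c2cc(OC)cc(OC)c2[C@@H]1c1ccc(OC)cc1
A7 | alternative 3 | 3,5-dimethoxy-2-(trimethylsilyl)phenyl trifluoromethanesulfonate | COc1cc(OC)c([Si](C)(C)C)c(OS(=O)(=O)C(F)(F)F)c1
A8 | alternative 3 | 3,5-dimethoxybenzyne | COC1=CC(OC)=CC#C1
A9 | alternative 3 | methyl (10S,11R)-2,4,7,9-tetramethoxy-10-(4-methoxyphenyl)-5-oxo-10,11-dihydro-5H-dibenzo[a,d][7]annulene-11-carboxylate (trans) | COc1ccc([C@@H]2[C@@H](C(=O)OC)c3cc(OC)cc(OC)c3C(=O)c3cc(OC)cc(OC)c32)cc1
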